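The central tetramethoxybenzene ring is bonded to C3 of each indole and both C2 positions are unsubstituted CH. Opening the two N1–C2 bonds therefore leaves, on each side, a C=CH2 unit (future C3 and C2) bridging the central ring and a benzene ring that carries a nitro group ortho to it (future N1 on C7a). In the forward sense one palladium-catalysed deoxygenation with CO closes both pyrrole rings at nitrogen in the same flask, even though the halves are different. The precursor, a 1,4-bis[1-(2-nitroaryl)vinyl]tetramethoxybenzene, comes from two tosylhydrazone carbene couplings on the dibromide; the phenol is masked as a methoxymethyl ether, because a silyl ether para to nitro would not survive LiOtBu.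

Key step: step 8

Assumption: the tosylhydrazones are drawn as E isomers, but either C=N geometry serves because it is erased when the diazoalkane forms; the nitrophenol ketone is bought as such, which avoids the poorly regioselective nitration of 3-hydroxyacetophenone; the target has no stereocentre.

Step 1
Reactants: 1 1,2,4,5-tetramethoxybenzene
Product: 2 1,4-dibromo-2,3,5,6-tetramethoxybenzene
Conditions: NBS (2.1 equiv), MeCN, 0 °C to rt
Reagents that add atoms: N-bromosuccinimide, O=C1CCC(=O)N1Br
Why: Electrophilic aromatic bromination of a very electron-rich arene whose only two free positions lie para to each other, so that twofold substitution can lead to one dibromide only.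

Step 2
Reactants: 3 1-(5-hydroxy-2-nitrophenyl)ethan-1-one
Product: 4 1-[5-(methoxymethoxy)-2-nitrophenyl]ethan-1-one
Conditions: MOMCl (1.3 equiv), iPr2NEt (1.6 equiv), CH2Cl2, 0 °C to rt
Reagents that add atoms: chloromethyl methyl ether, COCCl
Why: O-Alkylation of the acidic nitrophenol (acetal protection) gives an ether that has no electrophilic silicon for tert-butoxide to attack, so it should outlast two couplings with LiOtBu at 100 °C and hot DMF, and it becomes readily acid-labile only after its ring has turned into an electron-rich indole.

Step 3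
Reactants: 4 1-[5-(methoxymethoxy)-2-nitrophenyl]ethan-1-one
Product: 5 N'-{(1E)-1-[5-(methoxymethoxy)-2-nitrophenyl]ethylidene}-4-methylbenzenesulfonohydrazide
Conditions: TsNHNH2 (1.1 equiv), MeOH, 60 °C, no added acid
Reagents that add atoms: 4-methylbenzenesulfonohydrazide, Cc1ccc(S(=O)(=O)NN)cc1
Why: Condensation of the methyl ketone with tosylhydrazide gives the crystalline N-tosylhydrazone, and leaving out an acid catalyst keeps the acetal safe.

Step 4
Reactants: 6 1-(4-bromo-2-nitrophenyl)ethan-1-one
Product: 7 1-[4-(3-methylbut-2-en-1-yl)-2-nitrophenyl]ethan-1-one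
Conditions: Bu3SnCH2CH=CMe2 (1.2 equiv), Pd(PPh3)4 (5 mol%), DMF, 90 °C
Reagents that add atoms: tributyl(3-methylbut-2-en-1-yl)stannane, CCCC[Sn](CCCC)(CCCC)CC=C(C)C
Why: Stille cross-coupling under neutral conditions: oxidative addition is easy at the C–Br bond para to the acetyl group, the prenyl group is expected to be transferred through its CH2 terminus to give the linear isomer, and the stannane, unlike prenylzinc or prenylmagnesium reagents, does not add to the ketone or attack the nitro group.

Step 5
Reactants: 7 1-[4-(3-methylbut-2-en-1-yl)-2-nitrophenyl]ethan-1-one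
Product: 8 N'-{(1E)-1-[4-(3-methylbut-2-en-1-yl)-2-nitrophenyl]ethylidene}-4-methylbenzenesulfonohydrazide
Conditions: TsNHNH2 (1.1 equiv), MeOH, 60 °C
Reagents that add atoms: 4-methylbenzenesulfonohydrazide, Cc1ccc(S(=O)(=O)NN)cc1
Why: Same tosylhydrazone condensation as in step 3, in a neutral medium that leaves the trisubstituted alkene in place.

Step 6
Reactants: 2 1,4-dibromo-2,3,5,6-tetramethoxybenzene (3 equiv, excess recovered); 5 tosylhydrazone of ketone 4
Product: 10 1-bromo-2,3,5,6-tetramethoxy-4-{1-[5-(methoxymethoxy)-2-nitrophenyl]vinyl}benzene, via aryldiazoethane 9 (not isolated)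
Conditions: Pd2(dba)3 (2.5 mol%), XPhos (10 mol%), LiOtBu (2.4 equiv), 1,4-dioxane, 100 °C
Reagents that add atoms: none
Why: Barluenga cross-coupling: LiOtBu converts 5 into diazoalkane 9 (Bamford–Stevens fragmentation), the arylpalladium bromide from 2 takes it up as a carbene, migration of the aryl group to the carbene carbon forges the hindered C–C bond and β-hydride elimination from the methyl group releases the 1,1-diarylethene, while the excess of recoverable 2 and the lower reactivity of the more electron-rich bromide 10 should hold the reaction at one coupling.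

Step 7
Reactants: 10 1-bromo-2,3,5,6-tetramethoxy-4-{1-[5-(methoxymethoxy)-2-nitrophenyl]vinyl}benzene; 8 tosylhydrazone of ketone 7 (1.6 equiv, in portions)
Product: 12 1-{1-[5-(methoxymethoxy)-2-nitrophenyl]vinyl}-4-{1-[4-(3-methylbut-2-en-1-yl)-2-nitrophenyl]vinyl}-2,3,5,6-tetramethoxybenzene, via aryldiazoethane 11 (not isolated)
Conditions: Pd2(dba)3 (5 mol%), XPhos (20 mol%), LiOtBu (2.4 equiv per 8), 1,4-dioxane, 100 °C
Reagents that add atoms: none
Why: Second Barluenga cross-coupling by the same carbene migratory insertion and β-hydride elimination, with bulky electron-rich XPhos to drive oxidative addition into the C–Br bond flanked by two methoxy groups, portionwise 8 to keep diazoalkane 11 dilute, and the prenyl fragment deliberately brought in last so that its alkene meets palladium and base as rarely as possible.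

Step 8
Reactants: 12 1-{1-[5-(methoxymethoxy)-2-nitrophenyl]vinyl}-4-{1-[4-(3-methylbut-2-en-1-yl)-2-nitrophenyl]vinyl}-2,3,5,6-tetramethoxybenzene
Product: 14 5-(methoxymethoxy)-3-{2,3,5,6-tetramethoxy-4-[6-(3-methylbut-2-en-1-yl)-1H-indol-3-yl]phenyl}-1H-indole, via half-closed nitro indole 13 (not isolated)
Conditions: Pd(OAc)2 (10 mol%), 1,10-phenanthroline (20 mol%), CO (6 atm), dry DMF, 110 °C
Reagents that add atoms: none
Why: Pd(OAc)2 is reduced by CO to a zerovalent palladium–phenanthroline complex, which removes one oxygen from a nitro group as CO2 and so brings that arm to the nitroso stage. The N=O unit, the arene C7a–C3a bond and the adjacent C=CH2 group form a conjugated six-electron array that ring-closes between nitrogen and the CH2 carbon (a 6π electrocyclisation, 5-endo-trig in formal terms), a hydrogen shift from the new C2 restores aromaticity at the N-hydroxy stage and a second CO takes away the last oxygen; the same sequence on the other arm means that each of the two five-membered rings is closed in this mode, 13 being the expected halfway point because the nitro group without a para alkoxy donor is reduced more easily. The closest known reaction type is the palladium-catalysed reductive N-heterocyclisation of 2-nitrostyrenes with CO, the catalytic counterpart of the Cadogan–Sundberg indole synthesis, which is established for α-aryl-2-nitrostyrenes (giving 3-arylindoles) and for twofold closures within one molecule. No stereocentre is formed, and the aryl–indole axes, flanked on the indole side only by C2–H and C4–H, are expected to rotate freely. The selectivity required is chemoselectivity of each reduced nitrogen for its own ortho alkene over the prenyl double bond (nitroso-ene reaction or aziridination), over the other arm and over the central ring; it is secured by the conjugated, intramolecular placement of the partner alkene, by the position of the prenyl group meta to nitrogen and out of reach, and by the methoxy groups that block every ortho position of the central ring against six-membered-ring amination. Dry DMF suppresses over-reduction to anilines, and the neutral medium leaves the acetal, the methyl ethers and the prenyl group alone.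

Step 9
Reactants: 14 5-(methoxymethoxy)-3-{2,3,5,6-tetramethoxy-4-[6-(3-methylbut-2-en-1-yl)-1H-indol-3-yl]phenyl}-1H-indole
Product: 15 3-{2,3,5,6-tetramethoxy-4-[6-(3-methylbut-2-en-1-yl)-1H-indol-3-yl]phenyl}-1H-indol-5-ol
Conditions: HCl (1.25 M in MeOH), THF, 40 °C, argon
Reagents that add atoms: none
Why: Acid-catalysed acetal exchange with methanol frees the phenol and carries the formaldehyde unit away as its dimethyl acetal, under conditions too mild to cleave the aryl methyl ethers, to hydrate the prenyl alkene or to shift the 3-aryl groups, and argon guards the oxidation-prone 5-hydroxyindole.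

Compound list
1 | 1,2,4,5-tetramethoxybenzene | COc1cc(OC)c(OC)cc1OC | starting material
2 | 1,4-dibromo-2,3,5,6-tetramethoxybenzene | COc1c(OC)c(Br)c(OC)c(OC)c1Br | intermediate
3 | 1-(5-hydroxy-2-nitrophenyl)ethan-1-one | CC(=O)c1cc(O)ccc1[N+](=O)[O-] | starting material
4 | 1-[5-(methoxymethoxy)-2-nitrophenyl]ethan-1-one | CC(=O)c1cc(OCOC)ccc1[N+](=O)[O-] | intermediate
5 | N'-{(1E)-1-[5-(methoxymethoxy)-2-nitrophenyl]ethylidene}-4-methylbenzenesulfonohydrazide | C/C(=N\NS(=O)(=O)c1ccc(C)cc1)c1cc(OCOC)ccc1[N+](=O)[O-] | intermediate
6 | 1-(4-bromo-2-nitrophenyl)ethan-1-one | CC(=O)c1ccc(Br)cc1[N+](=O)[O-] | starting material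
7 | 1-[4-(3-methylbut-2-en-1-yl)-2-nitrophenyl]ethan-1-one | CC(=O)c1ccc(CC=C(C)C)cc1[N+](=O)[O-] | intermediate
8 | N'-{(1E)-1-[4-(3-methylbut-2-en-1-yl)-2-nitrophenyl]ethylidene}-4-methylbenzenesulfonohydrazide | C/C(=N\NS(=O)(=O)c1ccc(C)cc1)c1ccc(CC=C(C)C)cc1[N+](=O)[O-] | intermediate
9 | 2-(1-diazoethyl)-4-(methoxymethoxy)-1-nitrobenzene | CC(=[N+]=[N-])c1cc(OCOC)ccc1[N+](=O)[O-] | intermediate (not isolated)
10 | 1-bromo-2,3,5,6-tetramethoxy-4-{1-[5-(methoxymethoxy)-2-nitrophenyl]vinyl}benzene | C=C(c1cc(OCOC)ccc1[N+](=O)[O-])c1c(OC)c(OC)c(Br)c(OC)c1OC | intermediate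
11 | 1-(1-diazoethyl)-4-(3-methylbut-2-en-1-yl)-2-nitrobenzene | CC(=[N+]=[N-])c1ccc(CC=C(C)C)cc1[N+](=O)[O-] | intermediate (not isolated)
12 | 1-{1-[5-(methoxymethoxy)-2-nitrophenyl]vinyl}-4-{1-[4-(3-methylbut-2-en-1-yl)-2-nitrophenyl]vinyl}-2,3,5,6-tetramethoxybenzene | C=C(c1cc(OCOC)ccc1[N+](=O)[O-])c1c(OC)c(OC)c(C(=C)c2ccc(CC=C(C)C)cc2[N+](=O)[O-])c(OC)c1OC | intermediate (key-step precursor)
13 | 3-(2,3,5,6-tetramethoxy-4-{1-[5-(methoxymethoxy)-2-nitrophenyl]vinyl}phenyl)-6-(3-methylbut-2-en-1-yl)-1H-indole | C=C(c1cc(OCOC)ccc1[N+](=O)[O-])c1c(OC)c(OC)c(-c2c[nH]c3cc(CC=C(C)C)ccc23)c(OC)c1OC | intermediate (not isolated)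
14 | 5-(methoxymethoxy)-3-{2,3,5,6-tetramethoxy-4-[6-(3-methylbut-2-en-1-yl)-1H-indol-3-yl]phenyl}-1H-indole | COCOc1ccc2[nH]cc(-c3c(OC)c(OC)c(-c4c[nH]c5cc(CC=C(C)C)ccc45)c(OC)c3OC)c2c1 | intermediate (key-step product)
15 | 3-{2,3,5,6-tetramethoxy-4-[6-(3-methylbut-2-en-1-yl)-1H-indol-3-yl]phenyl}-1H-indol-5-ol (CNP0145408.0) | COc1c(OC)c(-c2c[nH]c3ccc(O)cc23)c(OC)c(OC)c1-c1c[nH]c2cc(CC=C(C)C)ccc12 | target

Total step count: 9
Longest linear sequence: 6 steps (2, 3, 6, 7, 8, 9)

Steps most likely to fail

1. Step 8. Deoxygenation may stall on the more electron-rich arm. Traces of water may over-reduce a nitro group to the amine. The prenyl double bond may migrate into conjugation through a palladium hydride at 110 °C. The fallback sets out from 12 and comes back at 14, and it reaches the nitrene level through azides instead of by deoxygenation. Fe powder and NH4Cl in EtOH–H2O at 75 °C should reduce both nitro groups without touching the three alkenes or the acetal, giving the bis-aniline F1. Copper-catalysed diazo transfer (imidazole-1-sulfonyl azide hydrogen sulfate, CuSO4, K2CO3, MeOH, rt) should convert it into the bis(aryl azide) F2. Diazotisation is avoided because a diazonium ion beside a 1-arylvinyl group would close to a cinnoline (Widman–Stoermer reaction). Thermolysis in xylene at 140 °C should expel nitrogen from both azides and close both pyrrole rings (thermal 2-azidostyrene to indole cyclisation), giving 14.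

2. Step 7. Oxidative addition into the electron-rich C–Br bond of 10, flanked by two methoxy groups, may be slower than thermal decay of the diazoalkane (azine formation, 1,2-hydrogen shift, oxygen transfer from the neighbouring nitro group). The hydrazone would then be consumed without coupling. The fallback sets out from 10 and 7 and comes back at 12, and it makes the bond by transmetalation and reductive elimination instead of carbene insertion. Miyaura borylation of 10 (B2pin2, KOAc, PdCl2(dppf), 1,4-dioxane, 90 °C) has no perishable partner, so a slow oxidative addition costs only time; it should give the pinacol boronate F3. Ketone 7 is deprotonated with KHMDS (THF, −78 °C) to the potassium enolate F4, which PhNTf2 traps as the enol triflate F5. Suzuki–Miyaura coupling of the two (Pd(OAc)2, SPhos, K3PO4, 1,4-dioxane–H2O, 60 °C) moves oxidative addition to the unhindered vinyl triflate and should give 12.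

3. Step 6. Control over single versus double coupling may be lost, followed by a tedious separation from excess dibromide, since both C–Br bonds react by the same pathway. The fallback sets out from 2 and comes back at 10, and it replaces statistical control by two different halogens. Bromine–lithium exchange with n-BuLi (1.0 equiv, THF, −78 °C) should give the aryllithium F6, which iodine converts into the bromo iodide F7. The Barluenga coupling with 5 (one equivalent of each partner, same catalyst and base, 80 °C, again via 9) should then take place only at the much more reactive C–I bond, giving 10.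

Further compounds
F1 | step 8 | 1-{1-[2-amino-5-(methoxymethoxy)phenyl]vinyl}-4-{1-[2-amino-4-(3-methylbut-2-en-1-yl)phenyl]vinyl}-2,3,5,6-tetramethoxybenzene (bis-aniline) | C=C(c1cc(OCOC)ccc1N)c1c(OC)c(OC)c(C(=C)c2ccc(CC=C(C)C)cc2N)c(OC)c1OC
F2 | step 8 | 1-{1-[2-azido-5-(methoxymethoxy)phenyl]vinyl}-4-{1-[2-azido-4-(3-methylbut-2-en-1-yl)phenyl]vinyl}-2,3,5,6-tetramethoxybenzene (bis(aryl azide)) | C=C(c1cc(OCOC)ccc1N=[N+]=[N-])c1c(OC)c(OC)c(C(=C)c2ccc(CC=C(C)C)cc2N=[N+]=[N-])c(OC)c1OC
F3 | step 7 | 4,4,5,5-tetramethyl-2-(2,3,5,6-tetramethoxy-4-{1-[5-(methoxymethoxy)-2-nitrophenyl]vinyl}phenyl)-1,3,2-dioxaborolane (pinacol boronate) | C=C(c1cc(OCOC)ccc1[N+](=O)[O-])c1c(OC)c(OC)c(B2OC(C)(C)C(C)(C)O2)c(OC)c1OC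
F4 | step 7 | potassium 1-[4-(3-methylbut-2-en-1-yl)-2-nitrophenyl]ethen-1-olate (potassium enolate) | [K+].C=C([O-])c1ccc(CC=C(C)C)cc1[N+](=O)[O-]
F5 | step 7 | 1-[4-(3-methylbut-2-en-1-yl)-2-nitrophenyl]vinyl trifluoromethanesulfonate (enol triflate) | C=C(OS(=O)(=O)C(F)(F)F)c1ccc(CC=C(C)C)cc1[N+](=O)[O-]
F6 | step 6 | (4-bromo-2,3,5,6-tetramethoxyphenyl)lithium (aryllithium) | [Li]c1c(OC)c(OC)c(Br)c(OC)c1OC
F7 | step 6 | 1-bromo-4-iodo-2,3,5,6-tetramethoxybenzene (bromo iodide) | COc1c(OC)c(I)c(OC)c(OC)c1Br
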